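The constants used here are those of an exercise; no experiment stands behind them.

Which of the four set-ups leaves the most target, and how much does each leave?

    starting material + by-product → side product (k1 = 0.0029 L mol⁻¹ s⁻¹)
    starting material + reagent ⇌ target + by-product (K2 = 0.28, k2 = 0.020 L mol⁻¹ s⁻¹)
    reagent ⇌ dormant form (K3 = 0.58, k3 = 0.063 s⁻¹)

| flask | starting material | reagent | remark | time |
|---|---|---|---|---|
| north | 1.5 M | 1.30 equiv | one stirred flow tank at steady state, fed with the mixture as stated, mean residence time 2.0 min |  |
| south-west | 1.5 M | 1.30 equiv (fed, over 1.60 min) | all but reagent at the start; reagent goes in evenly over 1.60 min, the run ends at 2.0 min | 2.0 min |
| north-east | 1.5 M | 1.30 equiv | a closed flask charged with all of it at once and left for 2.0 min | 2.0 min |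
| east | 1.5 M (fed, over 1.60 min) | 1.30 equiv | a stirred flask in which starting material is dosed at a steady rate over 1.60 min without added volume, worked up at 2.0 min | 2.0 min |

1. the set-up with the highest amount of target at the outlet or at the end, in percent of the starting material put in ("none" if the first two lie within 2 percentage points) (north / south-west / north-east / east / none)
2. amount of target at the outlet or at the end, in percent of the starting material put in, north
3. amount of target at the outlet or at the end, in percent of the starting material put in, south-west
4. amount of target at the outlet or at the end, in percent of the starting material put in, north-east
5. amount of target at the outlet or at the end, in percent of the starting material put in, east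

- the stated concentrations are those of everything mixed, before any reaction; amounts are the same in each set-up
- the feed brings no volume worth counting
- run time (south-west): 2.0 min

1. Two numbers seem at odds. In north-east, starting material has a half-life of 0.30 min on the forward rate of the target step, not counting the way back. The 2.0 min run holds about 6.75 such half-lives, and reagent is charged at 1.30 equiv. Yet my reckoning, with the side step left out, stops at 33.7% converted.

2. Reagent and dormant form relax with a half-life of 0.0673 min, far shorter than the run. So c(dormant form) can be taken as 0.58 times c(reagent), and the free share of the unused reagent is 0.633.

3. In north-east, by-product has a half-life of 2.7 min in the side step with starting material as charged, somewhat longer than the run. So a rough first estimate leaves that step out and sets c(by-product) equal to c(target).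

4. Let x be the converted fraction of starting material. The charge concentration cancels from the equilibrium of the target step, which leaves x·x = 0.177 · (1 − x) · (1.30 − x). Here 0.177 is the apparent equilibrium constant, 0.28 divided by 1.58, with reagent counted in both its forms. The root is 33.7%, an estimate of where the forward and back rates of the target step balance. That clears up the puzzle, since the forward half-life does not count the way back.

5. The early end is the forward half-life and the late end is the balance estimate. Joined, they lead me to expect target to rise quickly in north-east and then stand near 33.7%. The dosed flasks keep 0.400 min after dosing, longer than the north-east half-life, so I expect them near that estimate too, and north a little below it.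

6. The forecast gives 32.5% for north, 35.1% for south-west, 35.4% for north-east and 34.6% for east, so none, on the grounds that “every set-up ends close to the same equilibrium ceiling”. Its north-east figure lies 1.7 percentage points above my estimate.

7. The simulation gives 32.5%, 34.6%, 35.2% and 34.1% in that order, so the answer is none. North-east stands highest, 0.6 points above south-west.

8. A neighbouring flask repeats north-east with 0.520 equiv of reagent, all else held. Its apparent equilibrium constant stays 0.177, and the root of x·x = 0.177 · (1 − x) · (0.520 − x) is 20.9%. That flask holds 22.4% of target at 2.00 min, with 71.3% of the starting material still present.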